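**Retrosynthetic overview**

Numbering (cadinane): ring A = C1–C6 (C4=C5, C15H2OH on C4). Ring B = C1, C6, C7, C8, C9, C10 (C10=C14H2). C7 bears C11(=C13H2)–C12O2H, and C8 bears the ester O8–C1'(=O)–C2'(=CH2)–C3'H(OH)–C4'H2OH.
Enabling feature: ring A is a cyclohexene whose only double bond, C4=C5, lies opposite the C1–C2 edge, and C1 bears C10, an sp2 carbon that can be an acetyl C=O. C1–C6 and C2–C3 are therefore the two σ bonds of a Diels–Alder retron (diene C3=C4–C5=C6, dienophile C1=C2 of but-3-en-2-one).
Ring A is formed first by this catalyst-controlled [4+2] step. C1 is then epimerised to trans and C10=O is methylenated.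
Ring B is formed second. The unit C8(OH)–C9H2–C10(=C14H2) is the retron of a type-two carbonyl-ene reaction (C8–C9 bond), which places O8 axial, anti to the axial C11 arm.
C7 comes from an auxiliary-controlled alkylation and travels as a γ-lactone that masks O8 and C12. C13 (Mannich methylenation) and the acyl group (acid 25, from an asymmetric Morita–Baylis–Hillman reaction) are added last.

Key step: step 5

Assumption: the oxazaborolidinium salt made from (S)-α,α-diphenylprolinol is taken to leave the Si face of Cα of but-3-en-2-one open. This follows the facial model for acrylates and vinyl ketones bound through the carbonyl lone pair with an α-C–H···O contact.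

**Route**

Step 1
Reactants: 1 (S)-4-benzyl-1,3-oxazolidin-2-one; 2 (E)-but-2-enoyl chloride
Product: 3 (S)-4-benzyl-3-[(E)-but-2-enoyl]-1,3-oxazolidin-2-one
Conditions: n-BuLi, THF, −78 °C; then 2, −78 → 0 °C
Reagents that add atoms: none
Why: N-Acylation of the lithiated oxazolidinone by the acid chloride is a standard imide formation and touches no stereocentre.

Step 2
Reactants: 3 N-crotonoyl imide; 4 tert-butyl bromoacetate
Product: 5 tert-butyl (3S)-3-{[(4S)-4-benzyl-2-oxo-1,3-oxazolidin-3-yl]carbonyl}pent-4-enoate
Conditions: NaN(SiMe3)2, THF, −78 °C; then 4, −78 → −40 °C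
Reagents that add atoms: none
Why: Auxiliary-controlled (Evans) alkylation, in which γ-deprotonation gives the chelated Z-dienolate that reacts at its α-carbon with the bromoacetate on the face away from the benzyl group, which sets C7 (S) and moves the double bond out of conjugation to give the C6 vinyl group.

Step 3
Reactants: 5 alkylated imide
Product: 7 (4S)-4-ethenyloxolan-2-one, via hydroxy ester 6 (not isolated)
Conditions: LiBH4, H2O (1 equiv), Et2O, 0 °C; then p-TsOH·H2O (cat.), toluene, 80 °C
Reagents that add atoms: none
Why: Reductive cleavage of the imide by LiBH4 is faster than reduction of the hindered tert-butyl ester and releases the auxiliary, and acid then closes the γ-lactone, which masks O8 and C12 in one small ring without touching C7.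

Step 4
Reactants: 7 vinyl lactone; 8 tert-butyl(dimethyl)(prop-2-yn-1-yloxy)silane
Product: 9 diene lactone (4S)-4-[(1E)-3-(TBSO-methyl)buta-1,3-dien-1-yl]oxolan-2-one
Conditions: second-generation Hoveyda–Grubbs catalyst (5 mol %), ethene (1 atm), CH2Cl2, 40 °C
Reagents that add atoms: none
Why: Cross enyne metathesis, in which the ruthenium methylidene adds to the terminal alkyne and the resulting vinylcarbene is released by the terminal alkene 7, gives the 1,3-disubstituted diene with all atoms of both partners, and ethene-assisted secondary metathesis should favour the E isomer.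

Step 5
Reactants: 9 diene lactone; 10 but-3-en-2-one
Product: 11 endo adduct, the cis-(1R,6R,7S) acetylcyclohexene lactone (acetyl on C1 and lactone on C6 cis, C4=C5, CH2OTBS on C4)
Conditions: (S)-3,3-diphenyl-1-(2-methylphenyl)tetrahydro-1H,3H-pyrrolo[1,2-c][1,3,2]oxazaborole (20 mol %), Tf2NH (18 mol %), CH2Cl2, −78 → −40 °C
Reagents that add atoms: none
Why: The boron of the protonated oxazaborolidine binds the ketone oxygen of 10 and lowers its LUMO, and diene 9 adds in a concerted, asynchronous, suprafacial [4+2] cycloaddition in which C3–C2 bonding runs ahead of C6–C1 bonding. The closest known reaction type is the oxazaborolidinium-catalysed enantioselective Diels–Alder reaction of acyclic vinyl ketones and acrylates with 1- and 2-substituted butadienes. Ring A is closed in an intermolecular six-membered [4π+2π] annulation that makes C1–C6 and C2–C3 at once and moves the π bond to C4=C5, exactly where the target has it. C1 is set by the catalyst, whose aryl group covers the Re face of Cα so that C6 attacks the Si face, and C6 is set relative to C1 by the endo rule together with the E geometry of C5=C6, which puts C7 and the acetyl group cis. Regioselectivity is needed and is secured because the alkyl group on C6 and the CH2OTBS group on C4 both place the largest HOMO coefficient on C3, which pairs with the β-carbon C2. Face selectivity with respect to C7 is needed and rests on reagent control, since C7 holds two sterically similar ring CH2 groups (C8 and C11) and exerts little bias of its own, while the lactone, the silyl ether and any Z-diene stay untouched.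

Step 6
Reactants: 11 cis ketone
Product: 12 trans-(1S,6R,7S) acetylcyclohexene lactone
Conditions: DBU (0.5 equiv), toluene, 40 °C; recovered cis isomer is resubmitted
Reagents that add atoms: none
Why: Base-mediated epimerisation through the C1 enolate is under thermodynamic control and should favour the trans isomer with the acetyl group and the lactone substituent both pseudo-equatorial on ring A, which sets C1 as in the target, while C6 and C7 carry no acidic hydrogen.

Step 7
Reactants: 12 trans ketone
Product: 13 (1S,6S,7S) isopropenylcyclohexene lactone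
Conditions: Ph3PCH3Br (1.3 equiv), KOtBu (1.2 equiv), THF, 0 °C
Reagents that add atoms: methyltriphenylphosphonium bromide C[P+](c1ccccc1)(c1ccccc1)c1ccccc1.[Br-]
Why: Wittig methylenation of the methyl ketone is much faster than attack of the ylide on the lactone and turns C10 into the isopropenyl group (C9 and C14) next to a C1 centre that already has its more stable configuration.

Step 8
Reactants: 13 isopropenyl lactone
Product: 15 allyl (1S,6S,7S) hydroxy ester (C8H2OH free and C12 as allyl ester), via potassium carboxylate 14 (not isolated)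
Conditions: KOH (1.05 equiv), MeOH–H2O, rt, evaporate; then allyl bromide, DMF, 0 °C → rt
Reagents that add atoms: potassium hydroxide [K+].[OH-]; allyl bromide C=CCBr
Why: Saponification with one equivalent of hydroxide followed by O-alkylation of the carboxylate in DMF is the standard way to trap a ring-opened γ-lactone, and it frees O8–H while C12 becomes an allyl ester.

Step 9
Reactants: 15 hydroxy ester
Product: 16 (1S,6S,7S) aldehyde (C8HO)
Conditions: Dess–Martin periodinane, CH2Cl2, 0 °C, used at once
Reagents that add atoms: none
Why: Dess–Martin oxidation is fast and essentially neutral, so the primary alcohol should become the aldehyde before it can relactonise and without epimerisation at C7.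

Step 10
Reactants: 16 aldehyde
Product: 17 (1S,6S,7S,8S) trans-decalin alcohol (axial 8-OH, axial CH2CO2allyl on C7, C10=C14H2)
Conditions: Me2AlCl (1.5 equiv), CH2Cl2, −78 → −30 °C
Reagents that add atoms: none
Why: Type-two intramolecular carbonyl-ene reaction, in which the aluminium-bound aldehyde C8 is attacked by C9 of the isopropenyl group through a chair-like trans-decalin transition state where the oxygen must stand axial to take over a C14 hydrogen, closes ring B, sets C8 with O8 axial and anti to the axial C11 arm, and leaves the C10=C14 methylene group.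

Step 11
Reactants: 17 decalin alcohol
Product: 18 Mannich base (CH2NMe2 on C11, both C11 epimers, other centres unchanged)
Conditions: LiN(iPr)2 (2.5 equiv), THF, −78 °C; then CH2=NMe2+ I−, −78 → 0 °C
Reagents that add atoms: Eschenmoser's salt C=[N+](C)C.[I-]
Why: The Mannich reaction of the ester enolate (the alkoxide is carried along as its lithium salt) with Eschenmoser's salt adds C13, and lactonisation cannot compete because O8 and the C11 arm are trans-diaxial.

Step 12
Reactants: 18 Mannich base
Product: 20 (1S,6S,7R,8S) allyl acrylate alcohol (C11=C13H2), via ammonium iodide 19 (not isolated)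
Conditions: MeI, THF, rt; then DBU, 0 °C → rt
Reagents that add atoms: none
Why: Exhaustive N-methylation followed by base-induced E1cB loss of trimethylamine is the standard second half of an α-methylenation and removes the stereocentre at C11.

Step 13
Reactants: 21 (tert-butyldimethylsilyloxy)acetaldehyde; 22 1,1,1,3,3,3-hexafluoropropan-2-yl acrylate
Product: 23 hexafluoroisopropyl (3S)-4-(TBSO)-3-hydroxy-2-methylidenebutanoate
Conditions: β-isocupreidine (10 mol %), DMF, −55 °C
Reagents that add atoms: none
Why: Asymmetric Morita–Baylis–Hillman reaction, in which the quinidine-derived amine adds to the activated acrylate and its phenol OH directs the aldol and elimination steps, should set C3' as S (the same spatial sense as the R adducts of simple aldehydes).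

Step 14
Reactants: 23 Morita–Baylis–Hillman adduct
Product: 24 hexafluoroisopropyl (3S)-3,4-bis(TBSO)-2-methylidenebutanoate
Conditions: TBSOTf, 2,6-lutidine, CH2Cl2, 0 °C
Reagents that add atoms: tert-butyldimethylsilyl triflate CC(C)(C)[Si](C)(C)OS(=O)(=O)C(F)(F)F
Why: Silylation of the secondary allylic alcohol with the silyl triflate and a hindered base is fast at low temperature and avoids conjugate addition.

Step 15
Reactants: 24 bis-silyl ester
Product: 25 (3S)-3,4-bis(TBSO)-2-methylidenebutanoic acid
Conditions: LiOH, THF–H2O, 0 °C; then 1 M HCl to pH 4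
Reagents that add atoms: lithium hydroxide [Li+].[OH-]
Why: The electron-poor hexafluoroisopropyl ester is hydrolysed by hydroxide under very mild conditions, so the silyl ethers and C3' are not affected.

Step 16
Reactants: 20 acrylate alcohol; 25 side-chain acid
Product: 27 fully protected diester, via mixed anhydride 26 (not isolated)
Conditions: 25, 2,4,6-trichlorobenzoyl chloride, Et3N, toluene, rt; then 20, DMAP, toluene, rt → 40 °C
Reagents that add atoms: none
Why: Yamaguchi esterification through the mixed anhydride and DMAP is suited to the hindered axial C8 alcohol, forms the O8–C1' bond with retention at C8 and C3', and leaves the allyl ester alone.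

Step 17
Reactants: 27 protected diester
Product: 28 tris-TBS ether of the target (free C12 acid)
Conditions: Pd(PPh3)4 (5 mol %), N-methylaniline, THF, rt
Reagents that add atoms: none
Why: Tsuji–Trost deallylation, in which zerovalent palladium ionises only the allyl ester (O8 is homoallylic and O15 is a silyl ether) and the weakly nucleophilic aniline takes up the allyl group without adding to the acrylates.

Step 18
Reactants: 28 tris-TBS acid
Product: 29 target CNP0460913.4 (1S,6S,7R,8S,3'S)
Conditions: HF·pyridine, pyridine, THF, 0 °C → rt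
Reagents that add atoms: none
Why: Fluoride-driven cleavage of the three silyl ethers under buffered, weakly acidic conditions should spare both esters, the free acid and the acid-sensitive exocyclic methylene groups and gives the target.

**Compound list**

1 | (S)-4-benzyl-1,3-oxazolidin-2-one | O=C1N[C@@H](Cc2ccccc2)CO1 | starting material
2 | (E)-but-2-enoyl chloride | C/C=C/C(=O)Cl | starting material
3 | (S)-4-benzyl-3-[(E)-but-2-enoyl]-1,3-oxazolidin-2-one | C/C=C/C(=O)N1[C@@H](Cc2ccccc2)COC1=O | intermediate
4 | tert-butyl bromoacetate | CC(C)(C)OC(=O)CBr | starting material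
5 | tert-butyl (3S)-3-{[(4S)-4-benzyl-2-oxo-1,3-oxazolidin-3-yl]carbonyl}pent-4-enoate | CC(C)(C)OC(=O)C[C@H](C(=O)N1[C@@H](Cc2ccccc2)COC1=O)C=C | intermediate
6 | tert-butyl (3S)-3-(hydroxymethyl)pent-4-enoate | CC(C)(C)OC(=O)C[C@H](CO)C=C | intermediate
7 | (4S)-4-ethenyloxolan-2-one | O=C1C[C@H](CO1)C=C | intermediate
8 | tert-butyl(dimethyl)(prop-2-yn-1-yloxy)silane | C#CCO[Si](C)(C)C(C)(C)C | starting material
9 | diene lactone (E) | O=C1C[C@H](CO1)/C=C/C(=C)CO[Si](C)(C)C(C)(C)C | intermediate
10 | but-3-en-2-one | C=CC(C)=O | starting material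
11 | cis-(1R,6R,7S) acetylcyclohexene lactone | O=C1C[C@H](CO1)[C@H]2C=C(CO[Si](C)(C)C(C)(C)C)CC[C@H]2C(C)=O | intermediate
12 | trans-(1S,6R,7S) acetylcyclohexene lactone | O=C1C[C@H](CO1)[C@H]2C=C(CO[Si](C)(C)C(C)(C)C)CC[C@@H]2C(C)=O | intermediate
13 | (1S,6S,7S) isopropenylcyclohexene lactone | O=C1C[C@H](CO1)[C@H]2C=C(CO[Si](C)(C)C(C)(C)C)CC[C@@H]2C(C)=C | intermediate
14 | potassium carboxylate of the opened lactone | [K+].[O-]C(=O)C[C@H](CO)[C@H]1C=C(CO[Si](C)(C)C(C)(C)C)CC[C@@H]1C(C)=C | intermediate
15 | allyl hydroxy ester | C=CCOC(=O)C[C@H](CO)[C@H]1C=C(CO[Si](C)(C)C(C)(C)C)CC[C@@H]1C(C)=C | intermediate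
16 | allyl ester aldehyde | C=CCOC(=O)C[C@H](C=O)[C@H]1C=C(CO[Si](C)(C)C(C)(C)C)CC[C@@H]1C(C)=C | intermediate
17 | (1S,6S,7S,8S) trans-decalin alcohol | C=CCOC(=O)C[C@H]1[C@H]2C=C(CO[Si](C)(C)C(C)(C)C)CC[C@@H]2C(=C)C[C@@H]1O | intermediate
18 | Mannich base (C11 epimers) | C=CCOC(=O)C(CN(C)C)[C@H]1[C@H]2C=C(CO[Si](C)(C)C(C)(C)C)CC[C@@H]2C(=C)C[C@@H]1O | intermediate
19 | trimethylammonium iodide | [I-].C=CCOC(=O)C(C[N+](C)(C)C)[C@H]1[C@H]2C=C(CO[Si](C)(C)C(C)(C)C)CC[C@@H]2C(=C)C[C@@H]1O | intermediate
20 | (1S,6S,7R,8S) allyl acrylate alcohol | C=CCOC(=O)C(=C)[C@H]1[C@H]2C=C(CO[Si](C)(C)C(C)(C)C)CC[C@@H]2C(=C)C[C@@H]1O | intermediate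
21 | (tert-butyldimethylsilyloxy)acetaldehyde | O=CCO[Si](C)(C)C(C)(C)C | starting material
22 | 1,1,1,3,3,3-hexafluoropropan-2-yl acrylate | C=CC(=O)OC(C(F)(F)F)C(F)(F)F | starting material
23 | (3S) Morita–Baylis–Hillman adduct | C=C(C(=O)OC(C(F)(F)F)C(F)(F)F)[C@H](O)CO[Si](C)(C)C(C)(C)C | intermediate
24 | (3S) bis-TBS hexafluoroisopropyl ester | C=C(C(=O)OC(C(F)(F)F)C(F)(F)F)[C@H](O[Si](C)(C)C(C)(C)C)CO[Si](C)(C)C(C)(C)C | intermediate
25 | (3S)-3,4-bis(TBSO)-2-methylidenebutanoic acid | C=C(C(=O)O)[C@H](O[Si](C)(C)C(C)(C)C)CO[Si](C)(C)C(C)(C)C | intermediate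
26 | mixed 2,4,6-trichlorobenzoic anhydride of 25 | C=C(C(=O)OC(=O)c1c(Cl)cc(Cl)cc1Cl)[C@H](O[Si](C)(C)C(C)(C)C)CO[Si](C)(C)C(C)(C)C | intermediate
27 | fully protected diester | C=CCOC(=O)C(=C)[C@H]1[C@H]2C=C(CO[Si](C)(C)C(C)(C)C)CC[C@@H]2C(=C)C[C@@H]1OC(=O)C(=C)[C@H](O[Si](C)(C)C(C)(C)C)CO[Si](C)(C)C(C)(C)C | intermediate
28 | tris-TBS acid | C=C(C(=O)O)[C@H]1[C@H]2C=C(CO[Si](C)(C)C(C)(C)C)CC[C@@H]2C(=C)C[C@@H]1OC(=O)C(=C)[C@H](O[Si](C)(C)C(C)(C)C)CO[Si](C)(C)C(C)(C)C | intermediate
29 | CNP0460913.4 | C=C(C(=O)O)[C@H]1[C@H]2C=C(CO)CC[C@@H]2C(=C)C[C@@H]1OC(=O)C(=C)[C@H](O)CO | target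

**Step count and risks**

Total steps: 18. Longest linear sequence: 15 (steps 1–12 and 16–18).

Steps most likely to fail:

Step 5. The lactone carbonyl may tie up the catalyst. Endo or facial selectivity may also be too low, which would erode the C6/C7 relationship that nothing later can repair. The fallback replaces catalyst control by a covalently bound auxiliary; it sets out from 9 (and 1) and returns at 11. Compound 1 is lithiated and acylated with acryloyl chloride to the N-acryloyl imide F1. Et2AlCl (CH2Cl2, −78 °C) promotes the auxiliary-controlled Diels–Alder reaction of F1 with 9 to the endo imide adduct F2, in which the benzyl group shields the Re face of Cα. LiSEt (THF, 0 °C) exchanges the auxiliary for the S-ethyl thioester F3. A Fukuyama coupling (MeZnI, PdCl2(PPh3)2, toluene) turns F3 into 11.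

Step 10. Three failure modes are possible. Enolisation of the α-branched aldehyde may epimerise C7. Chloride may capture the C10 cation. The closure may be slow because the C11 arm has to become axial. The fallback closes the same bond by an aldol reaction and adds C14 afterwards; it sets out from 12 and returns at 17. Compound 12 is saponified to the potassium carboxylate F4 and allylated to the hydroxy keto ester F5 as in step 8. Dess–Martin oxidation gives the keto aldehyde F6. Soft enolisation of the methyl ketone (TiCl4, iPr2NEt, CH2Cl2, −78 °C) closes ring B by an intramolecular aldol reaction through a chelated chair that again needs an axial O8 and gives the ketol F7. Takai–Lombardo methylenation (Zn, CH2Br2, TiCl4) of the C10 ketone, which is non-basic and spares esters, gives 17.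

Step 4. The branched alkene may convert incompletely, or the E/Z selectivity of the new C5=C6 bond may be poor. The fallback builds the diene by cross-coupling; it sets out from 7 and returns at 9. Cross metathesis of 7 with vinylboronic acid pinacol ester (second-generation Hoveyda–Grubbs catalyst) gives the E-alkenyl boronate F8. 2-Bromoprop-2-en-1-ol is silylated (TBSCl, imidazole) to the bromoallyl silyl ether F9. Suzuki–Miyaura coupling of F8 with F9 (Pd(dppf)Cl2, K3PO4, THF–H2O) gives 9 with retention of the E geometry.

Further compounds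
F1 | step 5 | (S)-3-acryloyl-4-benzyl-1,3-oxazolidin-2-one | C=CC(=O)N1[C@@H](Cc2ccccc2)COC1=O
F2 | step 5 | endo imide adduct (cis, 1R,6R,7S) | O=C1C[C@H](CO1)[C@H]2C=C(CO[Si](C)(C)C(C)(C)C)CC[C@H]2C(=O)N3[C@@H](Cc4ccccc4)COC3=O
F3 | step 5 | S-ethyl thioester (cis) | O=C1C[C@H](CO1)[C@H]2C=C(CO[Si](C)(C)C(C)(C)C)CC[C@H]2C(=O)SCC
F4 | step 10 | potassium carboxylate of opened 12 | [K+].[O-]C(=O)C[C@H](CO)[C@H]1C=C(CO[Si](C)(C)C(C)(C)C)CC[C@@H]1C(C)=O
F5 | step 10 | allyl hydroxy keto ester | C=CCOC(=O)C[C@H](CO)[C@H]1C=C(CO[Si](C)(C)C(C)(C)C)CC[C@@H]1C(C)=O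
F6 | step 10 | allyl keto aldehyde | C=CCOC(=O)C[C@H](C=O)[C@H]1C=C(CO[Si](C)(C)C(C)(C)C)CC[C@@H]1C(C)=O
F7 | step 10 | trans-decalin ketol (C10 ketone, axial 8-OH) | C=CCOC(=O)C[C@H]1[C@H]2C=C(CO[Si](C)(C)C(C)(C)C)CC[C@@H]2C(=O)C[C@@H]1O
F8 | step 4 | (E)-alkenyl pinacol boronate of 7 | O=C1C[C@H](CO1)/C=C/B2OC(C)(C)C(C)(C)O2
F9 | step 4 | [(2-bromoprop-2-en-1-yl)oxy](tert-butyl)dimethylsilane | C=C(Br)CO[Si](C)(C)C(C)(C)C
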